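The route rests on cutting two bonds of the catechol-bearing dihydrobenzofuran at once: C2'–aryl and C3'–C3a'. The feature exploited is the C2'–C3' ethane unit of ring 2. It has one aryl group on C2' and two on C3', one of them ring B, attached through C3a' between two equivalent oxygens. One conjunctive coupling adds a 3,4-dimethoxyphenyl group and a symmetric gallate ring anti across an (E)-styrylboronate. This creates both bonds and both stereocentres, and no ring closes. The precursor is the lithium ate complex of (E)-3,5-dimethoxystyrylboronate, used as a hindered mac ester. Acid then closes ring 2, and the gallate ester launches a mirror-image second cycle for ring 1.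

Key step: step 7

**Conventions**
- Benzofuran numbering is used. Primed atoms belong to the catechol-bearing unit (dihydrofuran ring 2, benzo ring B). Unprimed atoms belong to the styryl-bearing unit (dihydrofuran ring 1, benzo ring A).
- mac = the diolate of cis-1,2-dimethyl-1,2-dihydroacenaphthylene-1,2-diol.
- Q = (2S,3S)-2-(3,4-dimethoxyphenyl)-3-(3,5-dimethoxyphenyl)-4-methoxy-2,3-dihydro-1-benzofuran-6-yl.
- L = (R,R)-1,1'-bis[bis(4-methoxy-3,5-dimethylphenyl)phosphino]-(S,S)-2,2'-bis[α-(dimethylamino)benzyl]ferrocene, a MandyPhos-type ligand. ent-L is its mirror image.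

**Assumption:** L denotes the antipode that places palladium on the Si face of C3'. Induction with a β-aryl alkenylboronate has not been mapped, so L and ent-L may have to be exchanged; both are commercial and the route stays the same.

**Design points**
- The target is (2R,3R) in ring 1 and (2'S,3'S) in ring 2, and both rings are trans. The two units have opposite local sense, so the second cycle needs ent-L.
- The boronic ester is the mac ester rather than the common pinacol ester. β-Substituted alkenyl pinacol ate complexes tend to hand the alkenyl group directly to palladium.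
- Bromine–lithium exchange with n-BuLi leaves no lithium halide, so palladium stays cationic.
- The triflate is installed last on the gallate, so it never sits beside a free phenoxide.
- Each dihydrofuran ring is closed by ionisation at C2 or C2'. The boron-derived oxygen leaves as water and a gallate oxygen becomes the ring oxygen. An invertive displacement would give the cis ring.

Step 1
Reactants: 1 methyl gallate (methyl 3,4,5-trihydroxybenzoate)
Product: 2 methyl 4-(benzyloxy)-3,5-dihydroxybenzoate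
Conditions: BnBr (1.0 equiv), KHCO3, KI (cat.), DMF, rt
Reagents that add atoms: benzyl bromide, BrCc1ccccc1
Why: Williamson etherification with a weak base that ionises only the most acidic hydroxyl, O4 para to the ester, so the central oxygen should be masked selectively.

Step 2
Reactants: 2 methyl 4-(benzyloxy)-3,5-dihydroxybenzoate
Product: 3 methyl 4-(benzyloxy)-3,5-bis(methoxymethoxy)benzoate
Conditions: MOMCl (2.5 equiv), K2CO3, acetone, 0 °C → rt
Reagents that add atoms: chloromethyl methyl ether, COCCl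
Why: O-alkylation of the two remaining, equivalent phenols to formaldehyde acetals, with the ester and the benzyl ether inert to carbonate.

Step 3
Reactants: 3 methyl 4-(benzyloxy)-3,5-bis(methoxymethoxy)benzoate
Product: 4 methyl 4-hydroxy-3,5-bis(methoxymethoxy)benzoate
Conditions: H2 (1 atm), Pd/C (10 %), EtOAc, rt
Reagents that add atoms: none
Why: Neutral hydrogenolysis of the benzyl aryl ether frees O4 alone, since MOM acetals and the benzoate are not reduced.

Step 4
Reactants: 4 methyl 4-hydroxy-3,5-bis(methoxymethoxy)benzoate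
Product: 5 methyl 3,5-bis(methoxymethoxy)-4-(trifluoromethylsulfonyloxy)benzoate
Conditions: Tf2O, pyridine, CH2Cl2, 0 °C
Reagents that add atoms: trifluoromethanesulfonic anhydride, O=S(=O)(OS(=O)(=O)C(F)(F)F)C(F)(F)F
Why: O-sulfonylation of the single free phenol in excess pyridine, which keeps the acetals intact and excludes sulfonyl migration because no neighbouring phenoxide exists.

Step 5
Reactants: 6 acenaphthoquinone
Product: 7 cis-1,2-dimethyl-1,2-dihydroacenaphthylene-1,2-diol (meso, mac diol)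
Conditions: AlMe3 (3 equiv), toluene, 0 °C → rt; aq. potassium sodium tartrate; recrystallisation
Reagents that add atoms: trimethylaluminium, C[Al](C)C
Why: Twofold 1,2-addition of methyl to the 1,2-diketone, in which the second methyl should enter anti to the bulky aluminium alkoxide to give the cis diol, and recrystallisation removes any trans isomer.

Step 6
Reactants: 8 1-ethynyl-3,5-dimethoxybenzene; 7 mac diol
Product: 10 (E)-2-(3,5-dimethoxyphenyl)vinylboronic acid mac ester, via styryl catechol boronate 9 (not isolated)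
Conditions: catecholborane, Cy2BH (10 mol %), THF, rt; then 7, rt
Reagents that add atoms: catecholborane, B1Oc2ccccc2O1
Why: Syn, anti-Markovnikov alkyne hydroboration fixes the E geometry, and transesterification then replaces the labile catechol by the more basic, preorganised cis diol.

Step 7
Reactants: 10 (E)-2-(3,5-dimethoxyphenyl)vinylboronic acid mac ester; 11 4-bromo-1,2-dimethoxybenzene; 5 methyl 3,5-bis(methoxymethoxy)-4-(trifluoromethylsulfonyloxy)benzoate
Product: 14 methyl 4-[(1S,2S)-2-(3,4-dimethoxyphenyl)-1-(3,5-dimethoxyphenyl)-2-(mac-boryl)ethyl]-3,5-bis(methoxymethoxy)benzoate, via 3,4-dimethoxyphenyllithium 12 (not isolated), via lithium ate complex 13 (not isolated)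
Conditions: 11, n-BuLi, THF, −78 °C; 10, −78 °C → rt; evaporate (removes n-BuBr); 5, Pd(OAc)2 (5 mol %), L (6 mol %), THF, 60 °C
Reagents that add atoms: none
Why: Proposed new method: oxidative addition of 5 to the zerovalent palladium–L complex gives a cationic aryl complex of divalent palladium that binds the alkene of 13, the 3,4-dimethoxyphenyl group shifts from boron to C2' on the face opposite palladium while palladium bonds C3', and reductive elimination with retention forms C3'–C3a'. The closest known reaction type is the enantioselective palladium-catalysed conjunctive (1,2-metallate) cross-coupling of alkenylboron ate complexes with aryl triflates, known for vinyl and β-alkyl alkenyl boronates with unhindered triflates but not for a β-aryl boronate with a 2,6-dioxygenated triflate. No ring is closed in this step. C3' is set by the chiral diphosphine, which selects the Si face of C3' for palladium, and C2' is set relative to it by the anti migration across the E alkene, giving the (1S,2S) boronate. The step needs the metallate shift to win over direct styryl or aryl transfer to palladium and over β-hydride elimination: the hindered mac diolate blocks the B–O–Pd contact needed for transmetallation, the halide-free ate complex keeps palladium cationic, and the chelating ligand leaves no free site for hydride elimination. Regiochemistry is inherent because only the boron-bearing carbon can accept the migrating group, the two ortho MOM ethers are equivalent so ring B poses no site question, and the para ester speeds oxidative addition without ever meeting free aryllithium.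

Step 8
Reactants: 14 mac boronate
Product: 15 methyl 4-[(1S,2S)-2-(3,4-dimethoxyphenyl)-1-(3,5-dimethoxyphenyl)-2-hydroxyethyl]-3,5-bis(methoxymethoxy)benzoate
Conditions: NaBO3·4H2O, THF/H2O, rt
Reagents that add atoms: sodium perborate, [Na+].[Na+].O[B-]1(O)OO[B-](O)(O)OO1
Why: Boronate oxidation by 1,2-shift of carbon from boron to peroxide oxygen, which retains configuration at C2' and is mild enough for the methyl ester and the acetals.

Step 9
Reactants: 15 triarylethanol
Product: 17 methyl (2S,3S)-2-(3,4-dimethoxyphenyl)-3-(3,5-dimethoxyphenyl)-4-hydroxy-2,3-dihydro-1-benzofuran-6-carboxylate (trans), via resorcinol alcohol 16 (not isolated)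
Conditions: conc. HCl (cat.), MeOH, high dilution, 40 °C
Reagents that add atoms: none
Why: Acetal cleavage followed by SN1 cycloetherification, in which either of the two equivalent phenols captures the dimethoxybenzyl cation at C2' in a five-membered closure, the trans isomer being both the less hindered and the thermodynamic outcome under reversible conditions while C3' is untouched.

Step 10
Reactants: 17 ring 2 phenol
Product: 18 methyl (2S,3S)-2-(3,4-dimethoxyphenyl)-3-(3,5-dimethoxyphenyl)-4-methoxy-2,3-dihydro-1-benzofuran-6-carboxylate (Q–CO2Me)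
Conditions: MeI, K2CO3, acetone, reflux
Reagents that add atoms: iodomethane, CI
Why: Williamson methylation of the one remaining phenol with a base too weak to touch the C3' hydrogen.

Step 11
Reactants: 18 Q–CO2Me
Product: 19 Q–CH2OH
Conditions: i-Bu2AlH (2.5 equiv), CH2Cl2, −78 → 0 °C; aq. potassium sodium tartrate
Reagents that add atoms: none
Why: Hydride reduction of the benzoate to the benzylic alcohol, with aryl ethers and the dihydrofuran inert.

Step 12
Reactants: 19 Q–CH2OH
Product: 21 Q–C≡CH, via aldehyde 20 (not isolated)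
Conditions: MnO2, THF, rt; then dimethyl (1-diazo-2-oxopropyl)phosphonate, K2CO3, MeOH, rt
Reagents that add atoms: dimethyl (1-diazo-2-oxopropyl)phosphonate, CC(=O)C(=[N+]=[N-])P(=O)(OC)OC
Why: Tandem benzylic oxidation and Seyferth–Gilbert homologation (Ohira–Bestmann variant), a known one-pot sequence for activated alcohols that uses only carbonate as base.

Step 13
Reactants: 21 Q–C≡CH; 7 mac diol
Product: 23 (E)-2-Q-vinylboronic acid mac ester, via catechol boronate 22 (not isolated)
Conditions: catecholborane, Cy2BH (10 mol %), THF, rt; then 7, rt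
Reagents that add atoms: catecholborane, B1Oc2ccccc2O1
Why: Syn hydroboration of the terminal aryl alkyne gives the E alkenylboron compound and transesterification installs the mac diolate, as in step 6.

Step 14
Reactants: 23 (E)-2-Q-vinylboronic acid mac ester; 24 4-bromoanisole; 5 gallate triflate
Product: 28 methyl 4-[(1R,2R)-2-hydroxy-2-(4-methoxyphenyl)-1-Q-ethyl]-3,5-bis(methoxymethoxy)benzoate, via 4-methoxyphenyllithium 25 (not isolated), via lithium ate complex 26 (not isolated), via mac boronate 27 (not isolated)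
Conditions: 24, n-BuLi, THF, −78 °C; 23, → rt; evaporate; 5, Pd(OAc)2 (5 mol %), ent-L (6 mol %), THF, 60 °C; then NaBO3·4H2O, THF/H2O, rt
Reagents that add atoms: sodium perborate, [Na+].[Na+].O[B-]1(O)OO[B-](O)(O)OO1
Why: Proposed new method: as in step 7, the cationic aryl complex of divalent palladium from 5 binds the alkene of 26, the 4-methoxyphenyl group shifts from boron to C2 anti to palladium and reductive elimination forms C3–C3a, the closest known type being the enantioselective conjunctive cross-coupling of alkenylboron ate complexes with aryl triflates; ent-L directs palladium to the Re face of C3, the anti shift across the E alkene fixes C2, C2' and C3' are too remote to interfere, and perborate then replaces boron by oxygen with retention.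

Step 15
Reactants: 28 triarylethanol
Product: 30 methyl (2R,3R)-4-hydroxy-2-(4-methoxyphenyl)-3-Q-2,3-dihydro-1-benzofuran-6-carboxylate (trans), via resorcinol alcohol 29 (not isolated)
Conditions: conc. HCl (cat.), MeOH, high dilution, 40 °C
Reagents that add atoms: none
Why: Acetal cleavage and SN1 cycloetherification through the 4-methoxybenzyl cation at C2 close ring 1 trans to the fixed C3, and any transient opening of ring 2 at C2'–O can only reclose to its trans form.

Step 16
Reactants: 30 ring 1 phenol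
Product: 31 methyl (2R,3R)-4-methoxy-2-(4-methoxyphenyl)-3-Q-2,3-dihydro-1-benzofuran-6-carboxylate
Conditions: MeI, K2CO3, acetone, reflux
Reagents that add atoms: iodomethane, CI
Why: Williamson methylation of the last free phenol, so that the next three steps run on a neutral, fully masked substrate.

Step 17
Reactants: 31 ester
Product: 32 [(2R,3R)-4-methoxy-2-(4-methoxyphenyl)-3-Q-2,3-dihydro-1-benzofuran-6-yl]methanol
Conditions: i-Bu2AlH (2.5 equiv), CH2Cl2, −78 → 0 °C; aq. potassium sodium tartrate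
Reagents that add atoms: none
Why: Hydride reduction of the benzoate to the benzylic alcohol, as in step 11.

Step 18
Reactants: 32 benzylic alcohol
Product: 33 (2R,3R)-4-methoxy-2-(4-methoxyphenyl)-3-Q-2,3-dihydro-1-benzofuran-6-carbaldehyde
Conditions: MnO2, CH2Cl2, rt
Reagents that add atoms: none
Why: Selective heterogeneous oxidation of a benzylic alcohol to the aldehyde under neutral conditions.

Step 19
Reactants: 33 aldehyde; 34 diethyl 4-methoxybenzylphosphonate
Product: 35 octamethyl ether of the target, (E)-stilbene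
Conditions: 34, NaH, THF, 0 °C; then 33, 0 °C → rt
Reagents that add atoms: none
Why: Horner–Wadsworth–Emmons olefination with a benzylic phosphonate gives the E stilbene, and adding the aldehyde to the preformed anion at low temperature lets carbonyl addition outrun deprotonation at C3.

Step 20
Reactants: 35 octamethyl ether
Product: 36 target CNP0107857.3, (2R,3R,2'S,3'S)
Conditions: BBr3 (excess), CH2Cl2, −78 °C → rt; H2O
Reagents that add atoms: none
Why: Lewis-acid cleavage of all eight aryl methyl ethers; a transient opening at C2–O or C2'–O can only reclose to the trans ring because C3 and C3' are not touched, and the styryl group at C6 lies too far from either benzylic position to cyclise.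

**Compound list**

1 | methyl gallate | COC(=O)c1cc(O)c(O)c(O)c1 | starting material
2 | methyl 4-(benzyloxy)-3,5-dihydroxybenzoate | COC(=O)c1cc(O)c(OCc2ccccc2)c(O)c1 | intermediate
3 | methyl 4-(benzyloxy)-3,5-bis(methoxymethoxy)benzoate | COCOc1cc(C(=O)OC)cc(OCOC)c1OCc1ccccc1 | intermediate
4 | methyl 4-hydroxy-3,5-bis(methoxymethoxy)benzoate | COCOc1cc(C(=O)OC)cc(OCOC)c1O | intermediate
5 | methyl 3,5-bis(methoxymethoxy)-4-(trifluoromethylsulfonyloxy)benzoate | COCOc1cc(C(=O)OC)cc(OCOC)c1OS(=O)(=O)C(F)(F)F | intermediate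
6 | acenaphthoquinone | O=C1C(=O)c2cccc3cccc1c23 | starting material
7 | cis-1,2-dimethyl-1,2-dihydroacenaphthylene-1,2-diol (mac diol, meso) | C[C@@]1(O)c2cccc3cccc(c23)[C@]1(C)O | intermediate
8 | 1-ethynyl-3,5-dimethoxybenzene | C#Cc1cc(OC)cc(OC)c1 | starting material
9 | 2-[(E)-3,5-dimethoxystyryl]-1,3,2-benzodioxaborole | COc1cc(/C=C/B2Oc3ccccc3O2)cc(OC)c1 | intermediate
10 | (E)-2-(3,5-dimethoxyphenyl)vinylboronic acid mac ester | COc1cc(/C=C/B2O[C@]3(C)c4cccc5cccc(c45)[C@]3(C)O2)cc(OC)c1 | intermediate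
11 | 4-bromo-1,2-dimethoxybenzene | COc1ccc(Br)cc1OC | starting material
12 | 3,4-dimethoxyphenyllithium | [Li]c1ccc(OC)c(OC)c1 | intermediate
13 | lithium (3,4-dimethoxyphenyl)[(E)-3,5-dimethoxystyryl](mac)borate | [Li+].COc1cc(/C=C/[B-]2(c3ccc(OC)c(OC)c3)O[C@]3(C)c4cccc5cccc(c45)[C@]3(C)O2)cc(OC)c1 | intermediate
14 | methyl 4-[(1S,2S)-2-(3,4-dimethoxyphenyl)-1-(3,5-dimethoxyphenyl)-2-(mac-boryl)ethyl]-3,5-bis(methoxymethoxy)benzoate | O1[C@]2(C)c3cccc4cccc(c34)[C@]2(C)OB1[C@H](c1ccc(OC)c(OC)c1)[C@H](c1c(OCOC)cc(C(=O)OC)cc1OCOC)c1cc(OC)cc(OC)c1 | intermediate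
15 | methyl 4-[(1S,2S)-2-(3,4-dimethoxyphenyl)-1-(3,5-dimethoxyphenyl)-2-hydroxyethyl]-3,5-bis(methoxymethoxy)benzoate | O[C@H](c1ccc(OC)c(OC)c1)[C@H](c1c(OCOC)cc(C(=O)OC)cc1OCOC)c1cc(OC)cc(OC)c1 | intermediate
16 | methyl 4-[(1S,2S)-2-(3,4-dimethoxyphenyl)-1-(3,5-dimethoxyphenyl)-2-hydroxyethyl]-3,5-dihydroxybenzoate | O[C@H](c1ccc(OC)c(OC)c1)[C@H](c1c(O)cc(C(=O)OC)cc1O)c1cc(OC)cc(OC)c1 | intermediate
17 | methyl (2S,3S)-2-(3,4-dimethoxyphenyl)-3-(3,5-dimethoxyphenyl)-4-hydroxy-2,3-dihydro-1-benzofuran-6-carboxylate | COC(=O)c1cc(O)c2c(c1)O[C@H](c1ccc(OC)c(OC)c1)[C@H]2c1cc(OC)cc(OC)c1 | intermediate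
18 | Q–CO2Me, the 4-methyl ether of 17 | COC(=O)c1cc(OC)c2c(c1)O[C@H](c1ccc(OC)c(OC)c1)[C@H]2c1cc(OC)cc(OC)c1 | intermediate
19 | Q–CH2OH | OCc1cc(OC)c2c(c1)O[C@H](c1ccc(OC)c(OC)c1)[C@H]2c1cc(OC)cc(OC)c1 | intermediate
20 | Q–CHO | O=Cc1cc(OC)c2c(c1)O[C@H](c1ccc(OC)c(OC)c1)[C@H]2c1cc(OC)cc(OC)c1 | intermediate
21 | Q–C≡CH | C#Cc1cc(OC)c2c(c1)O[C@H](c1ccc(OC)c(OC)c1)[C@H]2c1cc(OC)cc(OC)c1 | intermediate
22 | 2-[(E)-2-Q-vinyl]-1,3,2-benzodioxaborole | O1c2ccccc2OB1/C=C/c1cc(OC)c2c(c1)O[C@H](c1ccc(OC)c(OC)c1)[C@H]2c1cc(OC)cc(OC)c1 | intermediate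
23 | (E)-2-Q-vinylboronic acid mac ester | O1[C@]2(C)c3cccc4cccc(c34)[C@]2(C)OB1/C=C/c1cc(OC)c2c(c1)O[C@H](c1ccc(OC)c(OC)c1)[C@H]2c1cc(OC)cc(OC)c1 | intermediate
24 | 4-bromoanisole | COc1ccc(Br)cc1 | starting material
25 | 4-methoxyphenyllithium | [Li]c1ccc(OC)cc1 | intermediate
26 | lithium (4-methoxyphenyl)[(E)-2-Q-vinyl](mac)borate | [Li+].O1[C@]2(C)c3cccc4cccc(c34)[C@]2(C)O[B-]1(c1ccc(OC)cc1)/C=C/c1cc(OC)c2c(c1)O[C@H](c1ccc(OC)c(OC)c1)[C@H]2c1cc(OC)cc(OC)c1 | intermediate
27 | methyl 4-[(1R,2R)-2-(4-methoxyphenyl)-1-Q-2-(mac-boryl)ethyl]-3,5-bis(methoxymethoxy)benzoate | O1[C@]2(C)c3cccc4cccc(c34)[C@]2(C)OB1[C@@H](c1ccc(OC)cc1)[C@@H](c1c(OCOC)cc(C(=O)OC)cc1OCOC)c1cc(OC)c2c(c1)O[C@H](c1ccc(OC)c(OC)c1)[C@H]2c1cc(OC)cc(OC)c1 | intermediate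
28 | methyl 4-[(1R,2R)-2-hydroxy-2-(4-methoxyphenyl)-1-Q-ethyl]-3,5-bis(methoxymethoxy)benzoate | O[C@@H](c1ccc(OC)cc1)[C@@H](c1c(OCOC)cc(C(=O)OC)cc1OCOC)c1cc(OC)c2c(c1)O[C@H](c1ccc(OC)c(OC)c1)[C@H]2c1cc(OC)cc(OC)c1 | intermediate
29 | methyl 4-[(1R,2R)-2-hydroxy-2-(4-methoxyphenyl)-1-Q-ethyl]-3,5-dihydroxybenzoate | O[C@@H](c1ccc(OC)cc1)[C@@H](c1c(O)cc(C(=O)OC)cc1O)c1cc(OC)c2c(c1)O[C@H](c1ccc(OC)c(OC)c1)[C@H]2c1cc(OC)cc(OC)c1 | intermediate
30 | methyl (2R,3R)-4-hydroxy-2-(4-methoxyphenyl)-3-Q-2,3-dihydro-1-benzofuran-6-carboxylate | COC(=O)c1cc(O)c2c(c1)O[C@@H](c1ccc(OC)cc1)[C@@H]2c1cc(OC)c2c(c1)O[C@H](c1ccc(OC)c(OC)c1)[C@H]2c1cc(OC)cc(OC)c1 | intermediate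
31 | methyl (2R,3R)-4-methoxy-2-(4-methoxyphenyl)-3-Q-2,3-dihydro-1-benzofuran-6-carboxylate | COC(=O)c1cc(OC)c2c(c1)O[C@@H](c1ccc(OC)cc1)[C@@H]2c1cc(OC)c2c(c1)O[C@H](c1ccc(OC)c(OC)c1)[C@H]2c1cc(OC)cc(OC)c1 | intermediate
32 | [(2R,3R)-4-methoxy-2-(4-methoxyphenyl)-3-Q-2,3-dihydro-1-benzofuran-6-yl]methanol | OCc1cc(OC)c2c(c1)O[C@@H](c1ccc(OC)cc1)[C@@H]2c1cc(OC)c2c(c1)O[C@H](c1ccc(OC)c(OC)c1)[C@H]2c1cc(OC)cc(OC)c1 | intermediate
33 | (2R,3R)-4-methoxy-2-(4-methoxyphenyl)-3-Q-2,3-dihydro-1-benzofuran-6-carbaldehyde | O=Cc1cc(OC)c2c(c1)O[C@@H](c1ccc(OC)cc1)[C@@H]2c1cc(OC)c2c(c1)O[C@H](c1ccc(OC)c(OC)c1)[C@H]2c1cc(OC)cc(OC)c1 | intermediate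
34 | diethyl 4-methoxybenzylphosphonate | CCOP(=O)(Cc1ccc(OC)cc1)OCC | starting material
35 | octamethyl ether of the target, (2R,3R)-4-methoxy-2-(4-methoxyphenyl)-6-[(E)-4-methoxystyryl]-3-Q-2,3-dihydro-1-benzofuran | COc1ccc(/C=C/c2cc(OC)c3c(c2)O[C@@H](c2ccc(OC)cc2)[C@@H]3c2cc(OC)c3c(c2)O[C@H](c2ccc(OC)c(OC)c2)[C@H]3c2cc(OC)cc(OC)c2)cc1 | intermediate
36 | CNP0107857.3, (2R,3R,2'S,3'S) | Oc1ccc(/C=C/c2cc(O)c3c(c2)O[C@@H](c2ccc(O)cc2)[C@@H]3c2cc(O)c3c(c2)O[C@H](c2ccc(O)c(O)c2)[C@H]3c2cc(O)cc(O)c2)cc1 | target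

Total step count: 20. Longest linear sequence: 18 (steps 1–4 and 7–20).

**Steps most likely to fail**

1. Step 7.
   - What may go wrong: direct transfer of the styryl or aryl group from boron to palladium instead of the metallate shift, slow alkene binding by the crowded aryl palladium cation, β-hydride elimination after the shift, or weak facial discrimination.
   - Fallback (known chemistry, sets out from 5 and comes back at 17): ketone α-arylation replaces the three-component coupling, and a classical resolution replaces catalyst control. 3',4'-Dimethoxyacetophenone and 1-bromo-3,5-dimethoxybenzene (Pd2(dba)3, XPhos, NaOt-Bu, toluene) should give 1-(3,4-dimethoxyphenyl)-2-(3,5-dimethoxyphenyl)ethanone F1. A second α-arylation of its enolate with 5 (Pd(OAc)2, XPhos, K3PO4, toluene) should give the racemic triarylethanone F2. NaBH4 in MeOH should give the racemic triarylethanols F3. Catalytic HCl in MeOH, as in step 9, should give the racemic trans phenol F4. (1S)-Camphanic chloride and pyridine should give the camphanate of the (2S,3S) enantiomer F5 beside the camphanate of the (2R,3R) enantiomer F6, to be parted by crystallisation or chromatography. K2CO3 in MeOH should then release 17 from F5.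

2. Step 14.
   - What may go wrong: the same competition between metallate shift and direct transmetallation, now on a larger and more valuable alkenylboronate, and erosion of facial selectivity.
   - Fallback (known chemistry, sets out from 23 and comes back at 30): NaBO3·4H2O should oxidise 23 to the arylacetaldehyde F7. 4-Methoxyphenylmagnesium bromide should give the carbinol F8. Dess–Martin periodinane should give the deoxybenzoin F9. α-Arylation with 5 (Pd(OAc)2, XPhos, K3PO4, toluene) should give the triarylethanone F10, and NaBH4 should give the triarylethanols F11. Catalytic HCl in MeOH should close ring 1 trans. C3 is not controlled on this path, so 30 should form beside its (2S,3S) ring 1 diastereomer F12. Ring 2 is already enantiopure, so the two are diastereomers and can be parted by chromatography.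

3. Step 20.
   - What may go wrong: incomplete cleavage of eight ethers, acid-induced cationic oligomerisation through the electron-rich stilbene, and intermolecular arylation after opening of a dihydrofuran ring.
   - Fallback (sets out from 33 and comes back at 36): the ether cleavage is moved ahead of the olefination and the phenols are masked again as silyl ethers, so the stilbene never meets a Lewis acid. BBr3 on 33 should give the heptaphenol aldehyde F13. TBSCl and imidazole in DMF should give the heptakis(silyl ether) aldehyde F14. Diethyl 4-hydroxybenzylphosphonate, silylated in the same way, should give the silyloxybenzylphosphonate F15. Horner–Wadsworth–Emmons olefination of F14 with F15 (NaH, THF, 0 °C) should give the octakis(silyl ether) stilbene F16. Et3N·3HF in THF should then release 36.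

Further compounds
F1 | step 7 | 1-(3,4-dimethoxyphenyl)-2-(3,5-dimethoxyphenyl)ethanone | COc1cc(CC(=O)c2ccc(OC)c(OC)c2)cc(OC)c1
F2 | step 7 | methyl 4-[2-(3,4-dimethoxyphenyl)-1-(3,5-dimethoxyphenyl)-2-oxoethyl]-3,5-bis(methoxymethoxy)benzoate (racemic) | COCOc1cc(C(=O)OC)cc(OCOC)c1C(C(=O)c1ccc(OC)c(OC)c1)c1cc(OC)cc(OC)c1
F3 | step 7 | methyl 4-[2-(3,4-dimethoxyphenyl)-1-(3,5-dimethoxyphenyl)-2-hydroxyethyl]-3,5-bis(methoxymethoxy)benzoate (racemic, both diastereomers) | COCOc1cc(C(=O)OC)cc(OCOC)c1C(C(O)c1ccc(OC)c(OC)c1)c1cc(OC)cc(OC)c1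
F4 | step 7 | racemic trans phenol, 17 together with its enantiomer | COC(=O)c1cc(O)c2c(c1)O[C@H](c1ccc(OC)c(OC)c1)[C@H]2c1cc(OC)cc(OC)c1.COC(=O)c1cc(O)c2c(c1)O[C@@H](c1ccc(OC)c(OC)c1)[C@@H]2c1cc(OC)cc(OC)c1
F5 | step 7 | (1S,4R)-camphanate of 17 | COC(=O)c1cc(OC(=O)[C@@]23CC[C@@](C)(C(=O)O2)C3(C)C)c2c(c1)O[C@H](c1ccc(OC)c(OC)c1)[C@H]2c1cc(OC)cc(OC)c1
F6 | step 7 | (1S,4R)-camphanate of the enantiomer of 17 | COC(=O)c1cc(OC(=O)[C@@]23CC[C@@](C)(C(=O)O2)C3(C)C)c2c(c1)O[C@@H](c1ccc(OC)c(OC)c1)[C@@H]2c1cc(OC)cc(OC)c1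
F7 | step 14 | Q–CH2CHO | O=CCc1cc(OC)c2c(c1)O[C@H](c1ccc(OC)c(OC)c1)[C@H]2c1cc(OC)cc(OC)c1
F8 | step 14 | 1-(4-methoxyphenyl)-2-Q-ethanol (both carbinol epimers) | OC(Cc1cc(OC)c2c(c1)O[C@H](c1ccc(OC)c(OC)c1)[C@H]2c1cc(OC)cc(OC)c1)c1ccc(OC)cc1
F9 | step 14 | 1-(4-methoxyphenyl)-2-Q-ethanone | O=C(Cc1cc(OC)c2c(c1)O[C@H](c1ccc(OC)c(OC)c1)[C@H]2c1cc(OC)cc(OC)c1)c1ccc(OC)cc1
F10 | step 14 | methyl 4-[2-(4-methoxyphenyl)-2-oxo-1-Q-ethyl]-3,5-bis(methoxymethoxy)benzoate (both C3 epimers) | COCOc1cc(C(=O)OC)cc(OCOC)c1C(C(=O)c1ccc(OC)cc1)c1cc(OC)c2c(c1)O[C@H](c1ccc(OC)c(OC)c1)[C@H]2c1cc(OC)cc(OC)c1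
F11 | step 14 | methyl 4-[2-hydroxy-2-(4-methoxyphenyl)-1-Q-ethyl]-3,5-bis(methoxymethoxy)benzoate (mixture at C2 and C3) | COCOc1cc(C(=O)OC)cc(OCOC)c1C(C(O)c1ccc(OC)cc1)c1cc(OC)c2c(c1)O[C@H](c1ccc(OC)c(OC)c1)[C@H]2c1cc(OC)cc(OC)c1
F12 | step 14 | methyl (2S,3S)-4-hydroxy-2-(4-methoxyphenyl)-3-Q-2,3-dihydro-1-benzofuran-6-carboxylate | COC(=O)c1cc(O)c2c(c1)O[C@H](c1ccc(OC)cc1)[C@H]2c1cc(OC)c2c(c1)O[C@H](c1ccc(OC)c(OC)c1)[C@H]2c1cc(OC)cc(OC)c1
F13 | step 20 | heptaphenol aldehyde, fully demethylated 33 | O=Cc1cc(O)c2c(c1)O[C@@H](c1ccc(O)cc1)[C@@H]2c1cc(O)c2c(c1)O[C@H](c1ccc(O)c(O)c1)[C@H]2c1cc(O)cc(O)c1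
F14 | step 20 | heptakis(tert-butyldimethylsilyl) ether of F13 | O=Cc1cc(O[Si](C)(C)C(C)(C)C)c2c(c1)O[C@@H](c1ccc(O[Si](C)(C)C(C)(C)C)cc1)[C@@H]2c1cc(O[Si](C)(C)C(C)(C)C)c2c(c1)O[C@H](c1ccc(O[Si](C)(C)C(C)(C)C)c(O[Si](C)(C)C(C)(C)C)c1)[C@H]2c1cc(O[Si](C)(C)C(C)(C)C)cc(O[Si](C)(C)C(C)(C)C)c1
F15 | step 20 | diethyl 4-(tert-butyldimethylsilyloxy)benzylphosphonate | CCOP(=O)(Cc1ccc(O[Si](C)(C)C(C)(C)C)cc1)OCC
F16 | step 20 | octakis(tert-butyldimethylsilyl) ether of 36 | CC(C)(C)[Si](C)(C)Oc1ccc(/C=C/c2cc(O[Si](C)(C)C(C)(C)C)c3c(c2)O[C@@H](c2ccc(O[Si](C)(C)C(C)(C)C)cc2)[C@@H]3c2cc(O[Si](C)(C)C(C)(C)C)c3c(c2)O[C@H](c2ccc(O[Si](C)(C)C(C)(C)C)c(O[Si](C)(C)C(C)(C)C)c2)[C@H]3c2cc(O[Si](C)(C)C(C)(C)C)cc(O[Si](C)(C)C(C)(C)C)c2)cc1
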